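Take the easy step first: a slice of fluid in plug flow ages just as the closed flask does, so maple and cedar are one case and alder is the other.

all flasks: starting material 0.22 M

|  | time | remark |
|---|---|---|
| maple | 25 min | plug flow through a tube for 25 min, no back-mixing |
| cedar | 25 min | a closed flask charged with all of it at once and left for 25 min |
| alder |  | a single well-mixed tank run continuously and read at steady state, 25 min in it on average |
    starting material ⇌ intermediate (K1 = 37, k1 = 0.014 s⁻¹)
    starting material + target → side product (k2 = 0.050 M⁻¹ s⁻¹)
    intermediate ⇌ target (K3 = 1.6, k3 = 0.015 s⁻¹)
    target ⇌ isomer of the product (K4 = 18, k4 = 0.0069 s⁻¹)
- the set-up with the highest share of target in all that became target or side product or isomer of the product, at the outlet or at the end ("none" if the first two lie within 2 percentage points) (maple / cedar / alder / none)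
- share of target in all that became target or side product or isomer of the product, at the outlet or at the end, maple
- share of target in all that became target or side product or isomer of the product, at the outlet or at the end, cedar
- share of target in all that became target or side product or isomer of the product, at the outlet or at the end, alder
- percent here means starting material units held: one side product counts as two
- the stated concentrations are those of everything mixed, before any reaction; amounts are the same in each set-up
- run time (maple): 25 min

Here 10.3 is the turnover count: the forward rate constant from target to isomer of the product times the time spent, which is the number of chances a target unit gets to isomerise.

Does cedar reach equilibrium between target and isomer? Target's forward half-life, 1.67 min, is shorter than the run, so it probably does.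

Does intermediate hold it back? Intermediate and target relax together in 0.474 min, faster than target isomerises, so they travel as a pair. Target is a fraction 0.615 of that pair, which cuts the count to 6.37. That is still more than one, so I expect thermodynamic control of target against isomer in cedar and maple, with isomer per target near 18 and a share of about 5.26 % before side product is counted.

What does alder's spread of ages do? A balance on the isomer in alder, which leaves with the flow, gives isomer per target as the count divided by one plus the count over the equilibrium constant: 6.57, less than in cedar. Alder's share is then 13.2 % before side product, so I commit to alder.

The forecast says alder, with 4.8 % for maple, 4.8 % for cedar and 11.1 % for alder: “The well-mixed tank keeps a residence-time spread that holds the system well short of that equilibrium”.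

The simulation gives alder, with 4.44 % for maple, 4.44 % for cedar and 11.1 % for alder. In cedar, target's forward half-life of 1.7 min is short against the 25 min run, and at the end isomer stands at 75.0 % against 4.32 % target, 17.4 to one. Side product holds 17.9 % of cedar's charge, and the share lies below my 5.26 %.

Now take a flask like cedar charged at 0.37 M. The count contains no concentration, so it stays 10.3, and you should expect isomer per target near 18 again. The computed flask holds 68.0 % isomer against 3.91 % target, 17.4 to one, with side product at 25.6 % and a share of 4.01 %.

(The numbers come from no measurement; the rest is arithmetic.)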